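**Retrosynthetic overview**

1. The target comes from a cis-fused 7(11)-en-8-one that already carries the full C-3 ester, by α'-hydroxylation (C-9) and a final kinetic deconjugation to the isopropenyl ketone (C-7).
2. The side chain is joined by a Horner–Wadsworth–Emmons reaction between a C-3 phosphonoacetate and (R)-3-(angeloyloxy)butanal.
3. The cis-decalin comes from face-selective hydrogenation of a cross-conjugated 7(11),9-dien-8-one (C-10).
4. Both carbocycles form in one palladium-catalysed domino Heck reaction of an acyclic (Z)-β-iodo dienone: ring B first (quaternary C-5), ring A second.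
5. The acyclic chain comes from acylation and hydroiodination of an alkyne made by asymmetric allylboration of pent-4-ynal (C-3, C-4).

Atom labels C-1 to C-15 follow eremophilane numbering of the decalin: C-3 ester carbon, C-4 and C-5 methyl-bearing carbons, C-7 isopropenyl carbon, C-8 ketone, C-9 carbinol, C-10 ring-fusion CH. Ring A is the ketone ring, ring B the ester ring.

Assumption: the (S)-configured phosphoric acid in step 3 gives the (3R,4R)-alcohol as drawn; if the sense of induction is opposite, its enantiomer is used.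

**Step 1**
Reactants: 1 isoprene (2-methylbuta-1,3-diene)
Product: 2 (Z)-4,4,5,5-tetramethyl-2-(2-methylbut-2-en-1-yl)-1,3,2-dioxaborolane
Conditions: pinacolborane (1.0 equiv), FeCl2 (4 mol%), N-(2,6-diisopropylphenyl)-1-(pyridin-2-yl)methanimine (4 mol%), Mg (10 mol%), Et2O, 23 °C
Reagents that add atoms: pinacolborane, [H]B1OC(C)(C)C(C)(C)O1
Why: Iron-catalysed 1,4-hydroboration of a 2-substituted diene; hydrogen and boron are delivered to the two termini of the s-cis-bound diene, so the CH2B group and the new methyl end up cis (Z).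

**Step 2**
Reactants: 3 pent-4-yn-1-ol
Product: 4 pent-4-ynal
Conditions: TEMPO (10 mol%), PhI(OAc)2 (1.1 equiv), CH2Cl2, 23 °C
Reagents that add atoms: none
Why: Oxoammonium (TEMPO) oxidation stops cleanly at the aldehyde and leaves the alkyne alone.

**Step 3**
Reactants: 4 pent-4-ynal; 2 (Z)-allylboronate
Product: 6 (3R,4R)-2,3-dimethyloct-1-en-7-yn-4-ol, via borate ester 5 (not isolated)
Conditions: (S)-3,3'-bis(2,4,6-triisopropylphenyl)-1,1'-binaphthyl-2,2'-diyl hydrogen phosphate (5 mol%), toluene, −30 °C; then aq. NaHCO3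
Reagents that add atoms: none
Why: Brønsted-acid-catalysed allylboration through a closed chair (Zimmerman–Traxler) transition state; the Z-γ-methyl sits axial and gives the syn C-3/C-4 pair, and the chiral phosphate bound to the boronate oxygen selects the aldehyde face.

**Step 4**
Reactants: 6 alkynol; 7 2-(diethoxyphosphoryl)acetic acid
Product: 8 (3R,4R)-2,3-dimethyloct-1-en-7-yn-4-yl 2-(diethoxyphosphoryl)acetate
Conditions: EDC·HCl (1.3 equiv), DMAP (10 mol%), CH2Cl2, 0 → 23 °C
Reagents that add atoms: none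
Why: Steglich-type esterification at oxygen, so no stereocentre is touched; the phosphonoacetate masks the alcohol and is the handle for the later olefination.

**Step 5**
Reactants: 8 alkynyl phosphonoacetate; 9 3-methylbut-2-enoyl chloride
Product: 11 (3R,4R,7Z)-7-iodo-2,3,11-trimethyl-9-oxododeca-1,7,10-trien-4-yl 2-(diethoxyphosphoryl)acetate, via ynone 10 (not isolated)
Conditions: PdCl2(PPh3)2 (2 mol%), CuI (4 mol%), Et3N (1.2 equiv), THF, 0 → 23 °C; then NaI (3 equiv), AcOH, 23 °C
Reagents that add atoms: sodium iodide, [Na+].[I-]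
Why: Acyl Sonogashira coupling followed by conjugate hydroiodination of the ynone; anti addition gives the (Z)-β-iodo enone, with iodine cis to the carbonyl, which later holds C-8 on the same side as the new C-5–C-10 bond.

**Step 6** (key step, both rings)
Reactants: 11 (Z)-β-iodo dienone
Product: 14 (1R,2R,8aR)-1,8a-dimethyl-6-oxo-7-(propan-2-ylidene)-1,2,3,4,6,7,8,8a-octahydronaphthalen-2-yl 2-(diethoxyphosphoryl)acetate, via alkylpalladium iodide 12 (not isolated), via isopropenyl dienone 13 (not isolated)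
Conditions: Pd(OAc)2 (10 mol%), PPh3 (25 mol%), Et3N (3 equiv), MeCN (0.01 M), 80 °C
Reagents that add atoms: none
Why: Domino (zipper) intramolecular Mizoroki–Heck reaction: zerovalent palladium inserts into the vinyl carbon–iodine bond with retention, a 6-exo insertion of the 1,1-disubstituted alkene closes ring B and leaves neopentyl palladium 12 without a β-hydrogen, a second 6-exo insertion into the enone alkene closes ring A, and β-hydride elimination plus amine-mediated isomerisation gives the conjugated dienone. C-5 is set in the first insertion through a chair-like eclipsed transition state in which the C-3 and C-4 substituents and the palladium-bearing CH2 are equatorial, which places the angular methyl cis to the C-4 methyl.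

**Step 7**
Reactants: 14 cross-conjugated dienone
Product: 15 (1R,2R,4aR,8aS)-1,8a-dimethyl-6-oxo-7-(propan-2-ylidene)decahydronaphthalen-2-yl 2-(diethoxyphosphoryl)acetate
Conditions: H2 (1 atm), Pd/C (5 wt% palladium on carbon), EtOAc, 23 °C, stopped after 1 equiv H2
Reagents that add atoms: none
Why: Heterogeneous hydrogenation takes the trisubstituted ring enone alkene and leaves the tetrasubstituted exocyclic one; syn delivery to the convex face puts H-10 cis to the angular methyl (cis ring fusion), as is usual for angular-methyl octalones.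

**Step 8**
Reactants: 16 (R)-2-methyloxirane; 17 vinylmagnesium bromide
Product: 18 (R)-pent-4-en-2-ol
Conditions: CuI (10 mol%), THF, −40 → 0 °C; aq. NH4Cl
Reagents that add atoms: none
Why: Copper-catalysed Grignard opening of the epoxide at the CH2 carbon (SN2), so the stereocentre is not touched.

**Step 9**
Reactants: 18 (R)-pent-4-en-2-ol; 19 angelic acid [(Z)-2-methylbut-2-enoic acid]
Product: 21 (R)-pent-4-en-2-yl (Z)-2-methylbut-2-enoate, via mixed anhydride 20 (not isolated)
Conditions: 19, 2,4,6-trichlorobenzoyl chloride (1.2 equiv), Et3N (1.3 equiv), toluene, 23 °C; then 18, 80 °C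
Reagents that add atoms: none
Why: Yamaguchi-type mixed-anhydride esterification without DMAP acylates oxygen and keeps the Z (angelate) geometry.

**Step 10**
Reactants: 21 pentenyl angelate
Product: 23 (R)-4-oxobutan-2-yl (Z)-2-methylbut-2-enoate, via diol 22 (not isolated)
Conditions: OsO4 (2 mol%), NaIO4 (4 equiv), 2,6-lutidine, dioxane/H2O (3:1), 23 °C
Reagents that add atoms: osmium tetroxide, O=[Os](=O)(=O)=O; sodium periodate, [Na+].[O-]I(=O)(=O)=O
Why: Lemieux–Johnson cleavage; electrophilic OsO4 takes the electron-rich terminal alkene and not the conjugated trisubstituted angelate alkene.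

**Step 11**
Reactants: 15 decalin phosphonoacetate; 23 aldehyde
Product: 24 (1R,2R,4aR,8aS)-1,8a-dimethyl-6-oxo-7-(propan-2-ylidene)decahydronaphthalen-2-yl (2E,5R)-5-{[(2Z)-2-methylbut-2-enoyl]oxy}hex-2-enoate
Conditions: LiCl (1.5 equiv), iPr2NEt (1.2 equiv), MeCN, 0 → 23 °C
Reagents that add atoms: none
Why: Masamune–Roush Horner–Wadsworth–Emmons olefination gives the E-enoate; the weak amine base spares the β-acyloxy aldehyde and the ring ketone.

**Step 12**
Reactants: 24 enone ester
Product: 26 (1R,2R,4aS,5R,8aR)-5-hydroxy-1,8a-dimethyl-6-oxo-7-(propan-2-ylidene)decahydronaphthalen-2-yl (2E,5R)-5-{[(2Z)-2-methylbut-2-enoyl]oxy}hex-2-enoate, via potassium dienolate 25 (not isolated)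
Conditions: KN(SiMe3)2 (1.1 equiv), THF, −78 °C; then 2-(phenylsulfonyl)-3-phenyloxaziridine (1.3 equiv), −78 °C; aq. NH4Cl
Reagents that add atoms: 2-(phenylsulfonyl)-3-phenyloxaziridine, O=S(=O)(N1OC1c1ccccc1)c1ccccc1
Why: Kinetic α'-deprotonation of the enone (the ketone CH2 is far more acidic than any ester position) and Davis enolate hydroxylation; the oxaziridine approaches the convex face away from ring B, giving the equatorial 9-OH cis to H-10.

**Step 13**
Reactants: 26 hydroxy enone
Product: 28 (1R,2R,4aS,5R,7R,8aR)-5-hydroxy-1,8a-dimethyl-6-oxo-7-(prop-1-en-2-yl)decahydronaphthalen-2-yl (2E,5R)-5-{[(2Z)-2-methylbut-2-enoyl]oxy}hex-2-enoate (CNP0210874.1), via bis-silyl dienol ether 27 (not isolated)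
Conditions: TMSOTf (2.4 equiv), Et3N (3 equiv), CH2Cl2, −78 → −20 °C; then n-Bu4NF/AcOH (1:1.2, 2.5 equiv), THF, −78 → 0 °C
Reagents that add atoms: none
Why: Soft enolisation at the γ-methyl gives the extended silyl dienol ether (deconjugation); fluoride frees the dienolate, which is protonated kinetically at the α-carbon, axially from the face opposite the angular methyl, so the isopropenyl group ends equatorial (7R).

**Compound list**

1 | isoprene (2-methylbuta-1,3-diene) | C=CC(C)=C | starting material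
2 | (Z)-4,4,5,5-tetramethyl-2-(2-methylbut-2-en-1-yl)-1,3,2-dioxaborolane | C/C=C(\CB1OC(C)(C)C(C)(C)O1)C | intermediate
3 | pent-4-yn-1-ol | C#CCCCO | starting material
4 | pent-4-ynal | C#CCCC=O | intermediate
5 | 2-{[(3R,4R)-2,3-dimethyloct-1-en-7-yn-4-yl]oxy}-4,4,5,5-tetramethyl-1,3,2-dioxaborolane (borate ester) | C=C(C)[C@@H](C)[C@H](OB1OC(C)(C)C(C)(C)O1)CCC#C | intermediate (not isolated)
6 | (3R,4R)-2,3-dimethyloct-1-en-7-yn-4-ol | C=C(C)[C@@H](C)[C@H](O)CCC#C | intermediate
7 | 2-(diethoxyphosphoryl)acetic acid | CCOP(=O)(CC(=O)O)OCC | starting material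
8 | (3R,4R)-2,3-dimethyloct-1-en-7-yn-4-yl 2-(diethoxyphosphoryl)acetate | C=C(C)[C@@H](C)[C@H](OC(=O)CP(=O)(OCC)OCC)CCC#C | intermediate
9 | 3-methylbut-2-enoyl chloride | CC(C)=CC(=O)Cl | starting material
10 | (3R,4R)-2,3,11-trimethyl-9-oxododeca-1,10-dien-7-yn-4-yl 2-(diethoxyphosphoryl)acetate (ynone) | C=C(C)[C@@H](C)[C@H](OC(=O)CP(=O)(OCC)OCC)CCC#CC(=O)C=C(C)C | intermediate (not isolated)
11 | (3R,4R,7Z)-7-iodo-2,3,11-trimethyl-9-oxododeca-1,7,10-trien-4-yl 2-(diethoxyphosphoryl)acetate | C=C(C)[C@@H](C)[C@H](OC(=O)CP(=O)(OCC)OCC)CC/C(I)=C/C(=O)C=C(C)C | intermediate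
12 | {[(1R,2R,3R,6Z)-3-{[(diethoxyphosphoryl)acetyl]oxy}-1,2-dimethyl-6-(4-methyl-2-oxopent-3-en-1-ylidene)cyclohexyl]methyl}(iodo)palladium, ligands omitted | CC(C)=CC(=O)/C=C1/CC[C@@H](OC(=O)CP(=O)(OCC)OCC)[C@H](C)[C@@]1(C)C[Pd]I | intermediate (not isolated)
13 | (1R,2R,8aR)-1,8a-dimethyl-6-oxo-7-(prop-1-en-2-yl)-1,2,3,4,6,7,8,8a-octahydronaphthalen-2-yl 2-(diethoxyphosphoryl)acetate (C-7 epimers) | C=C(C)C1C[C@@]2(C)C(CC[C@@H](OC(=O)CP(=O)(OCC)OCC)[C@@H]2C)=CC1=O | intermediate (not isolated)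
14 | (1R,2R,8aR)-1,8a-dimethyl-6-oxo-7-(propan-2-ylidene)-1,2,3,4,6,7,8,8a-octahydronaphthalen-2-yl 2-(diethoxyphosphoryl)acetate | CC(C)=C1C[C@@]2(C)C(CC[C@@H](OC(=O)CP(=O)(OCC)OCC)[C@@H]2C)=CC1=O | intermediate
15 | (1R,2R,4aR,8aS)-1,8a-dimethyl-6-oxo-7-(propan-2-ylidene)decahydronaphthalen-2-yl 2-(diethoxyphosphoryl)acetate | CC(C)=C1C[C@@]2(C)[C@H](CC[C@@H](OC(=O)CP(=O)(OCC)OCC)[C@@H]2C)CC1=O | intermediate
16 | (R)-2-methyloxirane | C[C@@H]1CO1 | starting material
17 | vinylmagnesium bromide | C=C[Mg]Br | starting material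
18 | (R)-pent-4-en-2-ol | C[C@@H](O)CC=C | intermediate
19 | angelic acid [(Z)-2-methylbut-2-enoic acid] | C/C=C(/C)C(=O)O | starting material
20 | (Z)-2-methylbut-2-enoic 2,4,6-trichlorobenzoic anhydride | C/C=C(/C)C(=O)OC(=O)c1c(Cl)cc(Cl)cc1Cl | intermediate (not isolated)
21 | (R)-pent-4-en-2-yl (Z)-2-methylbut-2-enoate | C=CC[C@@H](C)OC(=O)/C(C)=C\C | intermediate
22 | (2R)-4,5-dihydroxypentan-2-yl (Z)-2-methylbut-2-enoate (C-4 epimers) | OCC(O)C[C@@H](C)OC(=O)/C(C)=C\C | intermediate (not isolated)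
23 | (R)-4-oxobutan-2-yl (Z)-2-methylbut-2-enoate | O=CC[C@@H](C)OC(=O)/C(C)=C\C | intermediate
24 | (1R,2R,4aR,8aS)-1,8a-dimethyl-6-oxo-7-(propan-2-ylidene)decahydronaphthalen-2-yl (2E,5R)-5-{[(2Z)-2-methylbut-2-enoyl]oxy}hex-2-enoate | CC(C)=C1C[C@@]2(C)[C@H](CC[C@@H](OC(=O)/C=C/C[C@@H](C)OC(=O)/C(C)=C\C)[C@@H]2C)CC1=O | intermediate
25 | potassium dienolate of 24 (enolate towards C-9) | CC(C)=C1C[C@@]2(C)[C@H](CC[C@@H](OC(=O)/C=C/C[C@@H](C)OC(=O)/C(C)=C\C)[C@@H]2C)C=C1[O-].[K+] | intermediate (not isolated)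
26 | (1R,2R,4aS,5R,8aR)-5-hydroxy-1,8a-dimethyl-6-oxo-7-(propan-2-ylidene)decahydronaphthalen-2-yl (2E,5R)-5-{[(2Z)-2-methylbut-2-enoyl]oxy}hex-2-enoate | CC(C)=C1C[C@@]2(C)[C@H](CC[C@@H](OC(=O)/C=C/C[C@@H](C)OC(=O)/C(C)=C\C)[C@@H]2C)[C@@H](O)C1=O | intermediate
27 | bis(trimethylsilyl) dienol ether of 26 (9-OSiMe3, 8-OSiMe3, C-7=C-8, isopropenyl) | C=C(C)C=1C[C@@]2(C)[C@H](CC[C@@H](OC(=O)/C=C/C[C@@H](C)OC(=O)/C(C)=C\C)[C@@H]2C)[C@@H](O[Si](C)(C)C)C=1O[Si](C)(C)C | intermediate (not isolated)
28 | (1R,2R,4aS,5R,7R,8aR)-5-hydroxy-1,8a-dimethyl-6-oxo-7-(prop-1-en-2-yl)decahydronaphthalen-2-yl (2E,5R)-5-{[(2Z)-2-methylbut-2-enoyl]oxy}hex-2-enoate | C=C(C)[C@H]1C[C@@]2(C)[C@H](CC[C@@H](OC(=O)/C=C/C[C@@H](C)OC(=O)/C(C)=C\C)[C@@H]2C)[C@@H](O)C1=O | target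

**Totals**

Total step count: 13. Longest linear sequence: 9 steps (2, 3, 4, 5, 6, 7, 11, 12, 13).

**Three steps most likely to fail**

Step 6. The neopentyl palladium 12 may close a cyclopropane onto the neighbouring enone alkene (3-exo) or insert too slowly into the trisubstituted alkene, and the sense of induction at C-5 rests on a transition-state argument. The fallback sets out from 8 and comes back at 14, building the rings one after the other. Ring-closing enyne metathesis of 8 (second-generation Grubbs catalyst, ethylene, CH2Cl2, 40 °C) gives the semicyclic diene phosphonoacetate F1. A thermal Diels–Alder reaction of F1 with 3-methylbuta-1,2-diene (toluene, 170 °C, sealed tube) adds the unsubstituted allene C=C, CH2 to the hindered diene terminus and anti to the neighbouring secondary methyl, and gives the skipped-diene phosphonoacetate F2. Oxidation of the doubly allylic ring CH2 of F2 (CrO3, 3,5-dimethylpyrazole, CH2Cl2, −20 °C) gives 14.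

Step 12. The strong base may attack the side-chain esters (γ-deprotonation, Michael addition), and the enolate can add to the sulfonimine by-product. The fallback sets out from 14 and comes back at 26, so that the C-9 oxygen is in place before the side chain is built. 1,4-Hydrosilylation of 14 with [(Ph3P)CuH]6 (5 mol%) and PhMe2SiH in toluene reduces only the ring enone, sets the cis fusion and gives the cross-conjugated silyl dienol ether phosphonoacetate F3. Rubottom oxidation of F3 (dimethyldioxirane, acetone, −78 °C; then HF·pyridine) gives the hydroxy enone phosphonoacetate F4. Olefination of F4 with 23 (LiCl, iPr2NEt, MeCN) gives 26.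

Step 13. Protonation at the γ-carbon returns 26, enolisation towards C-9 can scramble that centre, and the product can drift back into conjugation. The fallback sets out from 11 and comes back at 28, keeping the isopropenyl group from the Heck step onwards. The domino Heck reaction is run with Ag2CO3 in place of the amine (Pd(OAc)2, PPh3, MeCN, 60 °C) and the isopropenyl dienone 13 is isolated. 1,4-Hydrosilylation of 13 with [(Ph3P)CuH]6 and PhMe2SiH gives the silyl enol ether phosphonoacetate F5 (cis fusion, enol ether towards C-9). Rubottom oxidation (dimethyldioxirane, acetone, −78 °C; then HF·pyridine) gives the hydroxy ketone phosphonoacetate F6. Olefination of F6 with 23 (LiCl, iPr2NEt, MeCN) gives 28, the amine equilibrating C-7 to the equatorial epimer.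

**Further compounds**

F1 | step 6 | (1R,2R)-4-ethenyl-2,3-dimethylcyclohex-3-en-1-yl 2-(diethoxyphosphoryl)acetate | C=CC1=C(C)[C@@H](C)[C@H](OC(=O)CP(=O)(OCC)OCC)CC1
F2 | step 6 | (1R,2R,8aR)-1,8a-dimethyl-7-(propan-2-ylidene)-1,2,3,4,6,7,8,8a-octahydronaphthalen-2-yl 2-(diethoxyphosphoryl)acetate | CC(C)=C1C[C@@]2(C)C(CC[C@@H](OC(=O)CP(=O)(OCC)OCC)[C@@H]2C)=CC1
F3 | step 12 | (1R,2R,4aR,8aS)-6-{[dimethyl(phenyl)silyl]oxy}-1,8a-dimethyl-7-(propan-2-ylidene)-1,2,3,4,4a,7,8,8a-octahydronaphthalen-2-yl 2-(diethoxyphosphoryl)acetate | CC(C)=C1C[C@@]2(C)[C@H](CC[C@@H](OC(=O)CP(=O)(OCC)OCC)[C@@H]2C)C=C1O[Si](C)(C)c1ccccc1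
F4 | step 12 | (1R,2R,4aS,5R,8aR)-5-hydroxy-1,8a-dimethyl-6-oxo-7-(propan-2-ylidene)decahydronaphthalen-2-yl 2-(diethoxyphosphoryl)acetate | CC(C)=C1C[C@@]2(C)[C@H](CC[C@@H](OC(=O)CP(=O)(OCC)OCC)[C@@H]2C)[C@@H](O)C1=O
F5 | step 13 | (1R,2R,4aR,7R,8aS)-6-{[dimethyl(phenyl)silyl]oxy}-1,8a-dimethyl-7-(prop-1-en-2-yl)-1,2,3,4,4a,7,8,8a-octahydronaphthalen-2-yl 2-(diethoxyphosphoryl)acetate | C=C(C)[C@H]1C[C@@]2(C)[C@H](CC[C@@H](OC(=O)CP(=O)(OCC)OCC)[C@@H]2C)C=C1O[Si](C)(C)c1ccccc1
F6 | step 13 | (1R,2R,4aS,5R,7R,8aR)-5-hydroxy-1,8a-dimethyl-6-oxo-7-(prop-1-en-2-yl)decahydronaphthalen-2-yl 2-(diethoxyphosphoryl)acetate | C=C(C)[C@H]1C[C@@]2(C)[C@H](CC[C@@H](OC(=O)CP(=O)(OCC)OCC)[C@@H]2C)[C@@H](O)C1=O
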